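The numbers in the tables stem from a simulated flask for substances that don't exist.

Leave the early times aside at first: Wednesday's first reading is 3.25% of the substrate charge, and the scatter of one reading is 0.833% of that charge.

| setting | Wednesday's | Sunday's | Saturday's | Monday's | Tuesday's |
|---|---|---|---|---|---|
| substrate | 0.120 M | 0.0480 M | 0.120 M | 0.120 M | 0.120 M |
| coupling partner | 0.240 M | 0.168 M | 0.240 M | 0.120 M | 0.240 M |
| catalyst | 0.00120 M | 0.00120 M | 0.00240 M | 0.00120 M | 0.00780 M |
| time |  |  |  |  | 13 min |

| run | time / min | [product] / M |
|---|---|---|
| Wednesday's run | 0.52 | 0.0039 |
| Wednesday's run | 0.99 | 0.0077 |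
| Wednesday's run | 1.9 | 0.0161 |
| Wednesday's run | 3.6 | 0.0285 |
| Wednesday's run | 6.8 | 0.0487 |
| Wednesday's run | 13 | 0.0783 |
| Sunday's run | 0.52 | 0.0032 |
| Sunday's run | 0.99 | 0.0049 |
| Sunday's run | 1.9 | 0.0067 |
| Sunday's run | 3.6 | 0.0138 |
| Sunday's run | 6.8 | 0.0225 |
| Sunday's run | 13 | 0.0358 |
| Saturday's run | 0.52 | 0.0088 |
| Saturday's run | 0.99 | 0.0161 |
| Saturday's run | 1.9 | 0.0263 |
| Saturday's run | 3.6 | 0.0467 |
| Saturday's run | 6.8 | 0.0763 |
| Saturday's run | 13 | 0.1027 |
| Monday's run | 0.52 | 7 × 10⁻⁴ |
| Monday's run | 0.99 | 0.0033 |
| Monday's run | 1.9 | 0.0079 |
| Monday's run | 3.6 | 0.0143 |
| Monday's run | 6.8 | 0.0255 |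
| Monday's run | 13 | 0.0434 |

(readings scatter by 0.001 M)

- Overall: substrate + coupling partner -> product, with catalyst as catalyst.
- Constant volume, constant temperature.
- The analysis sees a species whether free or bound.
- "The second partner" is coupling partner.
- An order is taken over about fifteen percent of the charge, up and down.

- reaction order in [substrate] at the outset, round the charge of the Wednesday's run, defined at two percent of the substrate turned into product (one fixed amount of product, the same in the runs compared)
- reaction order in [coupling partner] at the outset, round the charge of the Wednesday's run, defined at two percent of the substrate turned into product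
- the Sunday's run starts with 0.0720 M less of substrate and of coupling partner than the Wednesday's run, and with no product. Compared where both hold the same amount of substrate, once fifteen percent of what the Sunday's run was charged with has turned into product, is the Sunday's run faster, slower or alike (within a tenth)?
- product in the Tuesday's run at 13 min, as a share of the substrate charged
- which of these the readings show (the second partner pairs with itself / the catalyst rests as a dimer / the substrate is lost by itself / the product reacts on with the second partner / nothing beyond the main steps / the product kills the catalyst)

Read each run as the fraction of the substrate charge still left. Treat substrate as the limiting reagent, because Tuesday's charge, like Wednesday's, holds twice as much coupling partner.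

Wednesday's last reading leaves 34.8% of the charge, so take the logarithm of charge over what is left and divide by the time: 0.0813 min⁻¹. Call this the clearing constant, an apparent pseudo-first-order constant. Freeze it, since Wednesday's run already gives 0.0753 min⁻¹ at 3.6 min.

But catalyst moves it. Saturday's run, with twice Wednesday's catalyst, gives 0.149 min⁻¹ at its last reading. The constant therefore rises 1.83 times, less than the catalyst does. Read that as a reading: one reading's scatter moves Saturday's value by about 0.00445 min⁻¹. As an exponent on catalyst it is 0.874.

Tuesday's flask holds 3.25 times Saturday's catalyst, so my reckoning carries that exponent over and gets 0.417 min⁻¹. At 13 min that makes 99.6% product. Watch the fraction left, which I put at 0.442%, less than the scatter.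

The forecast gives orders 0.3 in substrate and 1 in partner, alike, 88% and the product reacts on with the second partner, on the ground of “product being consumed at high product levels”, and its share stands below mine.

Tuesday's flask gives 97.9% at 13 min. Round Wednesday's charge the orders are 0.25 in substrate and 1.0 in coupling partner, Sunday's run and Wednesday's run are alike where they hold the same substrate, and the readings show that the catalyst rests as a dimer.

    catalyst + substrate ⇌ catalyst-substrate complex, settled at all times (75.30 M⁻¹)
    catalyst-substrate complex + coupling partner → product + catalyst + by-product (35.82 M⁻¹ min⁻¹)
    2 catalyst ⇌ resting dimer, settled at all times (4170 M⁻¹)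

That share means a clearing constant of 0.299 min⁻¹ for Tuesday's flask, less than my reckoned 0.417 min⁻¹. It is 3.68 times Wednesday's for 6.50 times the catalyst, an exponent of 0.695. Saturday's run, by its half-time of 5.02 min against Wednesday's 9.01 min, has a clearing constant of 0.138 min⁻¹ over its first half and an exponent of 0.843.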